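**Plan**

Numbering follows 6H-isochromene (C1, O2, C3, C4, C4a, C5, C6, C7, C8, C8a; ring A = pyran, ring B = carbocycle). The retrosynthesis first opens ring A at O2–C1 and puts back a silyl group at C5 and the protecting groups, then cuts ring B at C4a–C8a and C5–C6 together, then C7–C8 (aldol), the ester C–O bond and an ynamide C–N bond.
Enabling feature: ring B is a cyclohex-2-enone (C6=O, C5=C4a) with an exocyclic heteroatom-bearing alkylidene at C8a (C8a=C1H–O2) beside the sp3 pair C7/C8. That is the product pattern of a rhodium-catalysed [4+2] annulation of a 4-alkynal (C6–C7–C8–C8a≡C1) with an alkyne (C4a≡C5); the C1 hydrogen is the former formyl hydrogen.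
Helpers: N(Me)Ts on C1 (oxygen surrogate and leaving group), SiMe3 on C5 (regiocontrol, lost from the nucleophilic exocyclic carbon of the methylenepyran), a silyl ether on the C7 oxygen, and a tert-butyl ester.
Forward: side-chain alcohol + silylbutynoic acid → ester → ketene acetal → copper-catalysed aldol with methyl pyruvate (C7–C8) → bromoalkyne → ynamide → aldehyde; annulation with a silyl-capped alkynyl ketone builds ring B; one acid treatment closes ring A and removes all helpers.
Stereochemistry: C4 of the alcohol comes from (S)-1-bromo-2-methylbutane and its C2 from enzymatic reduction followed by Mitsunobu inversion; C7 and C8 (both R, hydroxyl and ester cis) come from the catalyst-controlled syn aldol; the E acrylate comes from the starting enoate.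

Key step: step 12

Assumption: tert-butyl (E)-4-oxobut-2-enoate is taken as a purchasable building block.

**Route**

Step 1
Reactants: 1 (S)-1-bromo-2-methylbutane; 2 N-methoxy-N-methylacetamide
Product: 4 (S)-4-methylhexan-2-one, via (S)-(2-methylbutyl)magnesium bromide 3 (not isolated)
Conditions: Mg, THF, reflux; then 2, 0 °C; aq. NH4Cl
Reagents that add atoms: none
Why: Grignard formation leaves the β-stereocentre untouched and the Weinreb ketone synthesis should stop at the methyl ketone through the stable magnesium chelate.

Step 2
Reactants: 4 (S)-4-methylhexan-2-one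
Product: 5 (2R,4S)-4-methylhexan-2-ol
Conditions: Lactobacillus brevis alcohol dehydrogenase, NADP+ (cat.), iPrOH, phosphate buffer (neutral), MgCl2 (trace), 30 °C
Reagents that add atoms: none
Why: enzymatic ketone reduction, in which an (R)-selective alcohol dehydrogenase delivers hydride to the si face of a methyl ketone with one small and one large substituent, so that C2 should be set (R) under enzyme control while C4 is untouched.

Step 3
Reactants: 6 4-(trimethylsilyl)but-3-yn-1-ol
Product: 7 4-(trimethylsilyl)but-3-ynoic acid
Conditions: CrO3, H2SO4, acetone/H2O, 0 °C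
Reagents that add atoms: water, O
Why: Jones oxidation of a primary homopropargylic alcohol through the aldehyde hydrate, with the silyl cap protecting the alkyne terminus.

Step 4
Reactants: 7 4-(trimethylsilyl)but-3-ynoic acid; 5 (2R,4S)-4-methylhexan-2-ol
Product: 8 (2S,4S)-4-methylhexan-2-yl 4-(trimethylsilyl)but-3-ynoate
Conditions: PPh3, DIAD, THF, 0 °C to rt
Reagents that add atoms: none
Why: Mitsunobu esterification, in which the carboxylate displaces the activated secondary alcohol with inversion (2R to 2S) and the acid is never activated as an acyl donor, which should avoid isomerisation of the 3-alkynoate to an allenoate.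

Step 5
Reactants: 8 (2S,4S)-4-methylhexan-2-yl 4-(trimethylsilyl)but-3-ynoate
Product: 10 the trimethylsilyl ketene acetal of the ester (E/Z mixture), via lithium enolate 9 (not isolated)
Conditions: LiN(iPr)2, THF, −78 °C; then Me3SiCl, −78 °C to rt; non-aqueous work-up
Reagents that add atoms: chlorotrimethylsilane, C[Si](C)(C)Cl
Why: kinetic ester enolisation followed by O-silylation, with the geometry left uncontrolled because both isomers are expected to converge on one adduct in step 6.

Step 6
Reactants: 10 the trimethylsilyl ketene acetal; 11 methyl pyruvate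
Product: 12 1-methyl 4-[(2S,4S)-4-methylhexan-2-yl] (2R,3R)-2-methyl-3-[(trimethylsilyl)ethynyl]-2-(trimethylsilyloxy)butanedioate
Conditions: [Cu((R,R)-tBu-box)](OTf)2 (cat.; tBu-box = 2,2'-(propane-2,2-diyl)bis(4-tert-butyl-4,5-dihydrooxazole)), THF, −78 °C; non-acidic work-up
Reagents that add atoms: none
Why: bis(oxazoline)copper-catalysed enantioselective Mukaiyama aldol, in which the pyruvate chelates divalent copper in the square plane, the (R,R)-ligand (opposite to the (S,S)-complex, whose established sense is si-face attack) should leave the re face open to set C7 (R), the open transition state should give the syn adduct (C8 R) from either ketene acetal geometry, silyl transfer delivers the tertiary alcohol already protected, and the bulky silyl cap is expected to block attack through the alkyne terminus.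

Step 7
Reactants: 12 the aldol adduct
Product: 13 1-methyl 4-[(2S,4S)-4-methylhexan-2-yl] (2R,3R)-3-(bromoethynyl)-2-methyl-2-(trimethylsilyloxy)butanedioate
Conditions: NBS, AgNO3 (cat.), acetone, rt, dark
Reagents that add atoms: N-bromosuccinimide, O=C1CCC(=O)N1Br
Why: silver-catalysed bromodesilylation of a C-silyl alkyne through the silver acetylide under neutral conditions, which should spare the hindered tertiary silyl ether and the C8 stereocentre.

Step 8
Reactants: 13 the bromoalkyne
Product: 14 1-methyl 4-[(2S,4S)-4-methylhexan-2-yl] (2R,3R)-2-methyl-3-{[methyl(4-methylbenzenesulfonyl)amino]ethynyl}-2-(trimethylsilyloxy)butanedioate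
Conditions: TsNHMe, CuSO4·5H2O (cat.), 1,10-phenanthroline (cat.), K2CO3, toluene, 65 °C
Reagents that add atoms: N-methyl-4-methylbenzenesulfonamide, CNS(=O)(=O)c1ccc(C)cc1
Why: copper-catalysed N-alkynylation of a sulfonamide with a 1-bromoalkyne (Ullmann-type C–N coupling, the standard ynamide synthesis), with an insoluble carbonate base that should be too weak to epimerise C8.

Step 9
Reactants: 14 the ynamide diester
Product: 15 (2S,4S)-4-methylhexan-2-yl (2R,3R)-3-methyl-2-{[methyl(4-methylbenzenesulfonyl)amino]ethynyl}-4-oxo-3-(trimethylsilyloxy)butanoate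
Conditions: iBu2AlH (slight excess), CH2Cl2, −78 °C; MeOH, then aq. KNaC4H4O6
Reagents that add atoms: none
Why: partial reduction of an α-siloxy methyl ester, whose tetrahedral aluminium hemiacetal is held by chelation to the α-oxygen until work-up, while the hindered secondary-alkyl ester and the ynamide should react more slowly at −78 °C.

Step 10
Reactants: 16 tert-butyl (E)-4-oxobut-2-enoate; 17 3-bromo-1-(trimethylsilyl)prop-1-yne
Product: 18 tert-butyl (E)-4-hydroxy-7-(trimethylsilyl)hept-2-en-6-ynoate (racemic)
Conditions: Zn dust, THF, 0 °C to rt; aq. NH4Cl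
Reagents that add atoms: none
Why: Barbier-type propargylation, in which the allenylzinc formed in the flask adds through its γ-carbon to the aldehyde in 1,2-fashion to give the homopropargylic alcohol, whose new stereocentre is left racemic because step 11 removes it.

Step 11
Reactants: 18 the homopropargylic alcohol
Product: 19 tert-butyl (E)-4-oxo-7-(trimethylsilyl)hept-2-en-6-ynoate
Conditions: Dess–Martin periodinane, CH2Cl2, 0 °C
Reagents that add atoms: none
Why: Dess–Martin oxidation under non-basic conditions, chosen so that the β,γ-alkynyl ketone is not isomerised to the allenyl ketone.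

Step 12
Reactants: 15 the ynamide aldehyde; 19 the silyl-capped alkynyl ketone
Product: 20 (2S,4S)-4-methylhexan-2-yl (1R,2R,6E)-5-[(3E)-5-tert-butoxy-2,5-dioxopent-3-en-1-yl]-2-methyl-6-{[methyl(4-methylbenzenesulfonyl)amino]methylidene}-3-oxo-4-(trimethylsilyl)-2-(trimethylsilyloxy)cyclohex-4-ene-1-carboxylate
Conditions: [Rh(cod)2]BF4 (cat.), 1,4-bis(diphenylphosphino)butane (cat.), H2 then Ar (catalyst activation), alkyne partner in excess, CH2Cl2, rt to 40 °C
Reagents that add atoms: none
Why: Proposed new method: the formyl C–H bond of 15 should add oxidatively to monovalent rhodium and the acyl rhodium hydride should add syn across the tethered ynamide, hydride to the electrophilic nitrogen-bearing carbon (C1) and rhodium to C8a, to give a five-membered acyl(alkenyl) rhodacycle of trivalent rhodium; 19 then inserts into the Rh–alkenyl bond (C8a–C4a) with silicon on the rhodium-bound carbon, and acyl–alkenyl reductive elimination forms C5–C6. The closest known reaction type is the rhodium-catalysed [4+2] annulation of 4-alkynals with alkynes, shown for carbon-substituted alkynals but not for an ynamide terminus combined with a 1-silylalkyne partner. Ring B is closed by reductive elimination from a seven-membered rhodacycle, an intermolecular [4+2] mode in which both new bonds are made at the metal, and the (E) geometry of the exocyclic C8a=C1 bond follows from the syn addition of Rh–H, although either geometry would serve because C1 becomes tetrahedral during step 13. No stereocentre is formed and none is at risk, since C7 is quaternary and C8 is not enolised under the neutral conditions. The step needs chemoselectivity for annulation over reductive elimination to the alkylidenecyclobutanone or trans addition leading to the cyclopentenone, which an excess of 19 and the wide-bite diphosphine should favour, and it needs one insertion regiochemistry, which the trimethylsilyl group should secure by ending up α to rhodium as it does in Larock-type annulations of silylalkynes. Insertion of the alkyne rather than the enoate C=C of 19 rests on the general preference of such rhodacycles for alkynes over 1,2-disubstituted alkenes.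

Step 13
Reactants: 20 the annulation product
Product: 22 (E)-3-[(7R,8R)-7-hydroxy-7-methyl-8-{[(2S,4S)-4-methylhexan-2-yl]oxycarbonyl}-6-oxo-7,8-dihydro-6H-isochromen-3-yl]prop-2-enoic acid, via tert-butyl ester 21 (not isolated)
Conditions: CF3CO2H/CH2Cl2, H2O (few equiv), 0 °C to rt
Reagents that add atoms: none
Why: acid-mediated cascade of known reaction types, in which the enol oxygen of the C3 ketone attacks the vinylogous N-sulfonyliminium carbon C1 and TsNHMe leaves (addition–elimination closing ring A by O2–C1), ipso-protonation at C5 of the resulting methylenepyran gives a pyrylium ion that loses the silyl group (protodesilylation), the tertiary silyl ether is hydrolysed and the tert-butyl ester is cleaved with loss of isobutene, all without touching C7 or C8.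

**Compound list**

1 | (S)-1-bromo-2-methylbutane | CC[C@H](C)CBr | starting material
2 | N-methoxy-N-methylacetamide | CC(=O)N(C)OC | starting material
3 | (S)-(2-methylbutyl)magnesium bromide | CC[C@H](C)C[Mg]Br | intermediate
4 | (S)-4-methylhexan-2-one | CC[C@H](C)CC(C)=O | intermediate
5 | (2R,4S)-4-methylhexan-2-ol | CC[C@H](C)C[C@@H](C)O | intermediate
6 | 4-(trimethylsilyl)but-3-yn-1-ol | C[Si](C)(C)C#CCCO | starting material
7 | 4-(trimethylsilyl)but-3-ynoic acid | C[Si](C)(C)C#CCC(=O)O | intermediate
8 | (2S,4S)-4-methylhexan-2-yl 4-(trimethylsilyl)but-3-ynoate | CC[C@H](C)C[C@H](C)OC(=O)CC#C[Si](C)(C)C | intermediate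
9 | lithium enolate of the ester: lithium 1-{[(2S,4S)-4-methylhexan-2-yl]oxy}-4-(trimethylsilyl)but-1-en-3-yn-1-olate (geometry not fixed) | CC[C@H](C)C[C@H](C)OC(O[Li])=CC#C[Si](C)(C)C | intermediate
10 | trimethylsilyl ketene acetal of the ester: 1-{[(2S,4S)-4-methylhexan-2-yl]oxy}-4-(trimethylsilyl)-1-(trimethylsilyloxy)but-1-en-3-yne (E/Z mixture) | CC[C@H](C)C[C@H](C)OC(O[Si](C)(C)C)=CC#C[Si](C)(C)C | intermediate
11 | methyl pyruvate | CC(=O)C(=O)OC | starting material
12 | 1-methyl 4-[(2S,4S)-4-methylhexan-2-yl] (2R,3R)-2-methyl-3-[(trimethylsilyl)ethynyl]-2-(trimethylsilyloxy)butanedioate | CC[C@H](C)C[C@H](C)OC(=O)[C@H](C#C[Si](C)(C)C)[C@@](C)(O[Si](C)(C)C)C(=O)OC | intermediate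
13 | 1-methyl 4-[(2S,4S)-4-methylhexan-2-yl] (2R,3R)-3-(bromoethynyl)-2-methyl-2-(trimethylsilyloxy)butanedioate | CC[C@H](C)C[C@H](C)OC(=O)[C@H](C#CBr)[C@@](C)(O[Si](C)(C)C)C(=O)OC | intermediate
14 | 1-methyl 4-[(2S,4S)-4-methylhexan-2-yl] (2R,3R)-2-methyl-3-{[methyl(4-methylbenzenesulfonyl)amino]ethynyl}-2-(trimethylsilyloxy)butanedioate | CC[C@H](C)C[C@H](C)OC(=O)[C@H](C#CN(C)S(=O)(=O)c1ccc(C)cc1)[C@@](C)(O[Si](C)(C)C)C(=O)OC | intermediate
15 | (2S,4S)-4-methylhexan-2-yl (2R,3R)-3-methyl-2-{[methyl(4-methylbenzenesulfonyl)amino]ethynyl}-4-oxo-3-(trimethylsilyloxy)butanoate | CC[C@H](C)C[C@H](C)OC(=O)[C@H](C#CN(C)S(=O)(=O)c1ccc(C)cc1)[C@@](C)(O[Si](C)(C)C)C=O | intermediate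
16 | tert-butyl (E)-4-oxobut-2-enoate | CC(C)(C)OC(=O)/C=C/C=O | starting material
17 | 3-bromo-1-(trimethylsilyl)prop-1-yne | C[Si](C)(C)C#CCBr | starting material
18 | tert-butyl (E)-4-hydroxy-7-(trimethylsilyl)hept-2-en-6-ynoate (racemic) | CC(C)(C)OC(=O)/C=C/C(O)CC#C[Si](C)(C)C | intermediate
19 | tert-butyl (E)-4-oxo-7-(trimethylsilyl)hept-2-en-6-ynoate | CC(C)(C)OC(=O)/C=C/C(=O)CC#C[Si](C)(C)C | intermediate
20 | (2S,4S)-4-methylhexan-2-yl (1R,2R,6E)-5-[(3E)-5-tert-butoxy-2,5-dioxopent-3-en-1-yl]-2-methyl-6-{[methyl(4-methylbenzenesulfonyl)amino]methylidene}-3-oxo-4-(trimethylsilyl)-2-(trimethylsilyloxy)cyclohex-4-ene-1-carboxylate | CC[C@H](C)C[C@H](C)OC(=O)[C@@H]1/C(=C\N(C)S(=O)(=O)c2ccc(C)cc2)C(CC(=O)/C=C/C(=O)OC(C)(C)C)=C([Si](C)(C)C)C(=O)[C@]1(C)O[Si](C)(C)C | intermediate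
21 | (2S,4S)-4-methylhexan-2-yl (7R,8R)-3-[(E)-3-tert-butoxy-3-oxoprop-1-en-1-yl]-7-hydroxy-7-methyl-6-oxo-7,8-dihydro-6H-isochromene-8-carboxylate | CC[C@H](C)C[C@H](C)OC(=O)[C@@H]1C2=COC(/C=C/C(=O)OC(C)(C)C)=CC2=CC(=O)[C@]1(C)O | intermediate
22 | (E)-3-[(7R,8R)-7-hydroxy-7-methyl-8-{[(2S,4S)-4-methylhexan-2-yl]oxycarbonyl}-6-oxo-7,8-dihydro-6H-isochromen-3-yl]prop-2-enoic acid | CC[C@H](C)C[C@H](C)OC(=O)[C@@H]1C2=COC(/C=C/C(=O)O)=CC2=CC(=O)[C@]1(C)O | target

**Step count and risks**

Total step count: 13. Longest linear sequence: 10 steps (steps 1, 2, 4, 5, 6, 7, 8, 9, 12, 13).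

Steps most likely to fail:

1. Step 12. The acyl rhodium hydride may leave by the competing intramolecular paths (reductive elimination to the alkylidenecyclobutanone, trans addition and closure to the cyclopentenone). The hindered silylalkyne may also insert too slowly or in the wrong orientation, or the enoate double bond of 19 may insert in its place. The fallback makes the same two bonds one after the other by known reactions; it sets out from 15 and 19 and comes back to the route at 21. Semihydrogenation of 15 (H2, Pd/CaCO3 poisoned with Pb(OAc)2, quinoline, EtOAc) should give the (Z)-enamide aldehyde F1, and iododesilylation of 19 (NIS, AgNO3 cat., acetone) should give the iodoalkyne F2. Nozaki–Hiyama–Kishi coupling of F1 with F2 (CrCl2, NiCl2 cat., THF) should form C5–C6 as the propargylic alcohol F3, Dess–Martin oxidation should then give the ynone F4, and anti addition of HI (LiI, AcOH, MeCN) should give the (Z)-β-iodoenone F5. An intramolecular Heck reaction (Pd(OAc)2, PPh3, Ag2CO3, MeCN, 60 °C; 6-exo-trig onto the enamide, β-hydride elimination restoring the enamide) should form C4a–C8a and give the C5-unsilylated cyclohexenone F6. Under the conditions of step 13, F6 should give 21 and from there 22.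

2. Step 6. The enyne ketene acetal may react through its alkyne terminus to give an allene, or the syn/anti and facial selectivities may be low with this hindered nucleophile. The fallback replaces catalyst control by a preformed-enolate aldol with separation of stereoisomers; it sets out from 8 (through its lithium enolate 9) and 11 and comes back at 12. Enolate 9 is added directly to 11 at −78 °C in THF, where the closed, chelated transition state should confine bond formation to the metal-bound α-carbon and give the lithium aldolate F7, which is silylated in the same flask with Me3SiCl to give 12. Because the ester is enantiopure, every stereoisomeric adduct is a diastereomer of 12, so 12 can be isolated by chromatography.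

3. Step 13. The nitrogen-to-oxygen exchange may stall (hydrolysis of the enamide without ring closure), or the long acid exposure needed for the tert-butyl ester may cause dehydration across C7–C8 or epimerisation at C8. The fallback separates the events and avoids a Brønsted acid for the ester; it sets out from 20, passes through 21 (isolated this time) and ends at 22. Et3N in MeCN should close ring A by addition–elimination of the C3 enolate oxygen at C1, with the sulfonamide as leaving group, to give the doubly silylated pyran F8. HF·pyridine in THF at 0 °C should then remove both silyl groups to give 21, and ZnBr2 in CH2Cl2 should cleave the tert-butyl ester to give 22.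

**Further compounds**

F1 | step 12 | (2S,4S)-4-methylhexan-2-yl (2R,3R)-3-methyl-2-{(Z)-2-[methyl(4-methylbenzenesulfonyl)amino]ethenyl}-4-oxo-3-(trimethylsilyloxy)butanoate | CC[C@H](C)C[C@H](C)OC(=O)[C@H](/C=C\N(C)S(=O)(=O)c1ccc(C)cc1)[C@@](C)(O[Si](C)(C)C)C=O
F2 | step 12 | tert-butyl (E)-7-iodo-4-oxohept-2-en-6-ynoate | CC(C)(C)OC(=O)/C=C/C(=O)CC#CI
F3 | step 12 | propargylic alcohol from F1 and F2 (both epimers at the carbinol carbon, the future C6) | CC[C@H](C)C[C@H](C)OC(=O)[C@H](/C=C\N(C)S(=O)(=O)c1ccc(C)cc1)[C@@](C)(O[Si](C)(C)C)C(O)C#CCC(=O)/C=C/C(=O)OC(C)(C)C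
F4 | step 12 | ynone from F3 (C6 ketone conjugated to the C5≡C4a triple bond) | CC[C@H](C)C[C@H](C)OC(=O)[C@H](/C=C\N(C)S(=O)(=O)c1ccc(C)cc1)[C@@](C)(O[Si](C)(C)C)C(=O)C#CCC(=O)/C=C/C(=O)OC(C)(C)C
F5 | step 12 | (Z)-β-iodoenone from F4 (iodine on C4a, cis to the C6 carbonyl) | CC[C@H](C)C[C@H](C)OC(=O)[C@H](/C=C\N(C)S(=O)(=O)c1ccc(C)cc1)[C@@](C)(O[Si](C)(C)C)C(=O)/C=C(\I)CC(=O)/C=C/C(=O)OC(C)(C)C
F6 | step 12 | analogue of 20 with hydrogen in place of the C5 silyl group (enamide geometry not fixed) | CC[C@H](C)C[C@H](C)OC(=O)[C@@H]1C(=CN(C)S(=O)(=O)c2ccc(C)cc2)C(CC(=O)/C=C/C(=O)OC(C)(C)C)=CC(=O)[C@]1(C)O[Si](C)(C)C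
F7 | step 6 | lithium alkoxide of the (2R,3R) aldol adduct (12 with O–Li in place of O–SiMe3) | CC[C@H](C)C[C@H](C)OC(=O)[C@H](C#C[Si](C)(C)C)[C@@](C)(O[Li])C(=O)OC
F8 | step 13 | 21 carrying SiMe3 at C5 and on the C7 oxygen | CC[C@H](C)C[C@H](C)OC(=O)[C@@H]1C2=COC(/C=C/C(=O)OC(C)(C)C)=CC2=C([Si](C)(C)C)C(=O)[C@]1(C)O[Si](C)(C)C
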